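**Plan**

1. Locants used below (carotenoid style): ring A = hydroxy-trimethylcyclohexene (C1'–C6') on the alkyne C7'≡C8'; chain C9'(CH3)=C10'–C11'=C12'–C15'=C15–C14=C13(CH3)–C12=; ring B = butenolide (C11, C10, C9, C19=O); ring C = dihydrofuran (O, C8, C7, C6, C5) fused to cyclohexane ring D (C1–C6, OH on C3).
2. First cut: the C12'–C15' sp2–sp2 single bond between the two unsubstituted E-CH=CH units, giving a C16 dienynyl stannane (ring A) and a C21 trienyl iodide (rings B, C, D). Both carbons are unhindered CH termini, remote from the two methyl branches, from ring B and from both hydroxyls, so two fully functionalised, unprotected halves can be joined under neutral conditions as the last step.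
3. Further cuts in the iodide half: O–C8 of ring C (back to an α-hydroxyallene, then to a 5,6-oxirane carrying the C7≡C8 alkyne), C8–C9 (Sonogashira on a 3-bromobutenolide), and O–C11/C10–C11 of ring B (tandem coupling–lactonisation). In the stannane half: C6'–C7' (Sonogashira) and C11'=C12' (stannyl olefination).
4. Forward: one enol triflate from actinol supplies rings A and D. Left: Sonogashira, oxidation, olefination. Right: ring B first, then the oxirane alkyne is attached at C9, ring C is closed (SN2' hydrogenolysis, then gold cycloisomerisation), the C15 aldehyde becomes the iodide, and the halves are united.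
5. Stereochemistry: C3' and C3 from (4R,6R)-actinol; C5/C6 by Sharpless epoxidation; C8 from the oxirane through the allene axis (anti hydride delivery) and axis-to-centre transfer. Olefin geometry comes from the E-enynol used twice, anti-oxymetalation (Z-ylidene), E-selective chromium olefinations and stereoretentive couplings.

Key step: step 21

Assumption: (4R,6R)-actinol, (2E)-3-methylpent-2-en-4-yn-1-ol, propiolic acid, CH2I2 and Bu3SnCl are bought, as are all reagents named only on Conditions or Reagents lines.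

**Route**

Step 1
Reactants: 1 (4R,6R)-4-hydroxy-2,2,6-trimethylcyclohexan-1-one
Product: 2 (4R,6R)-4-(tert-butyldimethylsilyloxy)-2,2,6-trimethylcyclohexan-1-one
Conditions: TBSCl, imidazole, DMF, rt
Reagents that add atoms: tert-butyldimethylsilyl chloride, CC(C)(C)[Si](C)(C)Cl
Why: Imidazole-promoted silylation of the only hydroxyl should protect the centre that becomes C3' and C3 without touching it.

Step 2
Reactants: 2 (4R,6R)-4-(tert-butyldimethylsilyloxy)-2,2,6-trimethylcyclohexan-1-one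
Product: 4 (4R)-4-(tert-butyldimethylsilyloxy)-2,6,6-trimethylcyclohex-1-en-1-yl trifluoromethanesulfonate, via lithium enolate 3 (not isolated)
Conditions: LiN(i-Pr)2, THF, −78 °C; PhNTf2, −78 °C → rt; NH4Cl work-up
Reagents that add atoms: N-phenylbis(trifluoromethanesulfonimide), O=S(=O)(N(c1ccccc1)S(=O)(=O)C(F)(F)F)C(F)(F)F
Why: Enolisation is possible only toward the methyl-bearing α-carbon (the other α-carbon is quaternary), and O-triflation of enolate 3 should give the tetrasubstituted enol triflate (enol triflate formation).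

Step 3
Reactants: 4 (4R)-4-(tert-butyldimethylsilyloxy)-2,6,6-trimethylcyclohex-1-en-1-yl trifluoromethanesulfonate; 5 (2E)-3-methylpent-2-en-4-yn-1-ol
Product: 6 (2E)-5-[(4R)-4-(tert-butyldimethylsilyloxy)-2,6,6-trimethylcyclohex-1-en-1-yl]-3-methylpent-2-en-4-yn-1-ol
Conditions: Pd(PPh3)4 (cat.), CuI (cat.), Et3N, DMF, 50 °C
Reagents that add atoms: none
Why: Sonogashira coupling of the alkenyl triflate with the terminal alkyne should form the C6'–C7' bond and leave the E geometry of the enynol untouched.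

Step 4
Reactants: 6 (2E)-5-[(4R)-4-(tert-butyldimethylsilyloxy)-2,6,6-trimethylcyclohex-1-en-1-yl]-3-methylpent-2-en-4-yn-1-ol
Product: 7 (2E)-5-[(4R)-4-(tert-butyldimethylsilyloxy)-2,6,6-trimethylcyclohex-1-en-1-yl]-3-methylpent-2-en-4-ynal
Conditions: MnO2, CH2Cl2, rt
Reagents that add atoms: none
Why: MnO2 should oxidise the allylic primary alcohol to the enal (allylic oxidation) without affecting the silyl ether or the enyne.

Step 5
Reactants: 8 diiodomethane; 9 Bu3SnCl
Product: 11 tributyl(diiodomethyl)stannane, via diiodomethyllithium 10 (not isolated)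
Conditions: LiN(SiMe3)2, THF/Et2O, −78 °C, dark; then Bu3SnCl, −78 °C → rt
Reagents that add atoms: none
Why: Deprotonation of CH2I2 by the hindered amide at low temperature gives carbenoid 10, which Bu3SnCl should trap at carbon (stannylation of an α-haloalkyllithium).

Step 6
Reactants: 7 (2E)-5-[(4R)-4-(tert-butyldimethylsilyloxy)-2,6,6-trimethylcyclohex-1-en-1-yl]-3-methylpent-2-en-4-ynal; 11 tributyl(diiodomethyl)stannane
Product: 12 tributyl{(1E,3E)-6-[(4R)-4-(tert-butyldimethylsilyloxy)-2,6,6-trimethylcyclohex-1-en-1-yl]-4-methylhexa-1,3-dien-5-yn-1-yl}stannane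
Conditions: CrCl2, DMF/THF, rt, dark
Reagents that add atoms: none
Why: Takai–Hodgson olefination: the geminal dichromium species formed from 11 adds to the aldehyde and eliminates to give the E-alkenylstannane, creating the C11'=C12' bond.

Step 7
Reactants: 12 tributyl{(1E,3E)-6-[(4R)-4-(tert-butyldimethylsilyloxy)-2,6,6-trimethylcyclohex-1-en-1-yl]-4-methylhexa-1,3-dien-5-yn-1-yl}stannane
Product: 13 (1R)-3,5,5-trimethyl-4-[(3E,5E)-3-methyl-6-(tributylstannyl)hexa-3,5-dien-1-yn-1-yl]cyclohex-3-en-1-ol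
Conditions: Bu4NF, THF, 0 °C → rt
Reagents that add atoms: none
Why: Fluoride desilylation should free the C3' hydroxyl, the alkenylstannane being stable to Bu4NF.

Step 8
Reactants: 4 (4R)-4-(tert-butyldimethylsilyloxy)-2,6,6-trimethylcyclohex-1-en-1-yl trifluoromethanesulfonate
Product: 14 methyl (4R)-4-(tert-butyldimethylsilyloxy)-2,6,6-trimethylcyclohex-1-ene-1-carboxylate
Conditions: Pd(OAc)2 (cat.), PPh3, CO (1 atm), MeOH, Et3N, DMF, 60 °C
Reagents that add atoms: carbon monoxide, [C-]#[O+]; methanol, CO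
Why: Palladium-catalysed alkoxycarbonylation of the alkenyl triflate (CO insertion, methanolysis) should install C7 as an ester.

Step 9
Reactants: 14 methyl (4R)-4-(tert-butyldimethylsilyloxy)-2,6,6-trimethylcyclohex-1-ene-1-carboxylate
Product: 16 [(4R)-4-(tert-butyldimethylsilyloxy)-2,6,6-trimethylcyclohex-1-en-1-yl]methanol, via enal 15 (not isolated)
Conditions: i-Bu2AlH, CH2Cl2, −78 → 0 °C; Rochelle salt work-up
Reagents that add atoms: none
Why: Hydride reduction of the enoate with i-Bu2AlH passes through enal 15 and should stop at the allylic alcohol needed to direct the epoxidation (1,2-reduction).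

Step 10
Reactants: 16 [(4R)-4-(tert-butyldimethylsilyloxy)-2,6,6-trimethylcyclohex-1-en-1-yl]methanol
Product: 17 [(1R,4S,6R)-4-(tert-butyldimethylsilyloxy)-2,2,6-trimethyl-7-oxabicyclo[4.1.0]heptan-1-yl]methanol
Conditions: Ti(Oi-Pr)4 (cat.), D-(−)-diethyl tartrate (cat.), t-BuOOH, 4 Å MS, CH2Cl2, −20 °C
Reagents that add atoms: tert-butyl hydroperoxide, CC(C)(C)OO
Why: Sharpless asymmetric epoxidation: the titanium D-(−)-tartrate complex should deliver oxygen to the face of C5=C6 anti to the C3 silyloxy group under reagent control, setting C5 and C6.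

Step 11
Reactants: 17 [(1R,4S,6R)-4-(tert-butyldimethylsilyloxy)-2,2,6-trimethyl-7-oxabicyclo[4.1.0]heptan-1-yl]methanol
Product: 18 (1S,4S,6R)-4-(tert-butyldimethylsilyloxy)-2,2,6-trimethyl-7-oxabicyclo[4.1.0]heptane-1-carbaldehyde
Conditions: Pr4N[RuO4] (cat.), NMO, 4 Å MS, CH2Cl2, rt
Reagents that add atoms: none
Why: Ley–Griffith oxidation should give the aldehyde under non-acidic conditions that leave oxirane and silyl ether intact, and C6 has no α-hydrogen to epimerise.

Step 12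
Reactants: 18 (1S,4S,6R)-4-(tert-butyldimethylsilyloxy)-2,2,6-trimethyl-7-oxabicyclo[4.1.0]heptane-1-carbaldehyde
Product: 19 tert-butyl{[(1R,3S,6R)-6-ethynyl-1,5,5-trimethyl-7-oxabicyclo[4.1.0]heptan-3-yl]oxy}dimethylsilane
Conditions: dimethyl (1-diazo-2-oxopropyl)phosphonate, K2CO3, MeOH, 0 °C → rt
Reagents that add atoms: dimethyl (1-diazo-2-oxopropyl)phosphonate, COP(=O)(OC)C(=[N+]=[N-])C(C)=O
Why: Ohira–Bestmann (Seyferth–Gilbert) homologation should convert the non-enolisable aldehyde into the terminal alkyne C7≡C8 under mild carbonate conditions.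

Step 13
Reactants: 19 tert-butyl{[(1R,3S,6R)-6-ethynyl-1,5,5-trimethyl-7-oxabicyclo[4.1.0]heptan-3-yl]oxy}dimethylsilane
Product: 20 (1R,3S,6R)-6-ethynyl-1,5,5-trimethyl-7-oxabicyclo[4.1.0]heptan-3-ol
Conditions: Bu4NF, THF, 0 °C → rt
Reagents that add atoms: none
Why: Fluoride desilylation at this robust stage avoids any fluoride or acid treatment once the butenolide and the allylic ether are present.

Step 14
Reactants: 21 propiolic acid
Product: 22 (2E)-2,3-dibromoprop-2-enoic acid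
Conditions: Br2, CHCl3, 0 °C → rt, dark
Reagents that add atoms: bromine, BrBr
Why: Anti addition of bromine across the alkyne (electrophilic bromination) should give the E-dibromide, in which the C3 bromine is cis to the carboxyl group.

Step 15
Reactants: 22 (2E)-2,3-dibromoprop-2-enoic acid; 5 (2E)-3-methylpent-2-en-4-yn-1-ol
Product: 24 (5Z)-3-bromo-5-[(2E)-4-hydroxy-2-methylbut-2-en-1-ylidene]furan-2(5H)-one, via bromoenynoic acid 23 (not isolated)
Conditions: Pd(PPh3)4 (cat.), CuI (cat.), Et3N, MeCN, rt, dark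
Reagents that add atoms: none
Why: Tandem Sonogashira coupling and 5-exo-dig lactonisation: the more electrophilic, less hindered β-bromide couples first to give 23, whose carboxylate adds anti across the metal-activated alkyne to close ring B as the Z-ylidene butenolide.

Step 16
Reactants: 24 (5Z)-3-bromo-5-[(2E)-4-hydroxy-2-methylbut-2-en-1-ylidene]furan-2(5H)-one; 20 (1R,3S,6R)-6-ethynyl-1,5,5-trimethyl-7-oxabicyclo[4.1.0]heptan-3-ol
Product: 25 (5Z)-3-{[(1R,4S,6R)-4-hydroxy-2,2,6-trimethyl-7-oxabicyclo[4.1.0]heptan-1-yl]ethynyl}-5-[(2E)-4-hydroxy-2-methylbut-2-en-1-ylidene]furan-2(5H)-one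
Conditions: Pd(PPh3)4 (cat.), CuI (cat.), i-Pr2NEt, THF/DMF, 40 °C
Reagents that add atoms: none
Why: Sonogashira coupling of the activated α-bromo butenolide with terminal alkyne 20 should form the C8–C9 bond.

Step 17
Reactants: 25 (5Z)-3-{[(1R,4S,6R)-4-hydroxy-2,2,6-trimethyl-7-oxabicyclo[4.1.0]heptan-1-yl]ethynyl}-5-[(2E)-4-hydroxy-2-methylbut-2-en-1-ylidene]furan-2(5H)-one
Product: 26 (5Z)-3-{2-[(2R,4S)-2,4-dihydroxy-2,6,6-trimethylcyclohexylidene]ethenyl}-5-[(2E)-4-hydroxy-2-methylbut-2-en-1-ylidene]furan-2(5H)-one with S allene axis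
Conditions: Pd2(dba)3·CHCl3 (cat.), PPh3, HCO2H, Et3N, THF, 0 °C → rt
Reagents that add atoms: none
Why: Palladium-catalysed formate hydrogenolysis of a propargylic C–O electrophile in the SN2' sense: zerovalent palladium opens the oxirane at C8 anti to the C6–O bond and hydride is passed from palladium to C8 with retention, so hydrogen ends anti to the departed oxygen, the butenolide lies on the side of the C5 hydroxyl (S axis) and C5 keeps its configuration.

Step 18
Reactants: 26 (5Z)-3-{2-[(2R,4S)-2,4-dihydroxy-2,6,6-trimethylcyclohexylidene]ethenyl}-5-[(2E)-4-hydroxy-2-methylbut-2-en-1-ylidene]furan-2(5H)-one with S allene axis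
Product: 27 (5Z)-3-[(2R,6S,7aR)-6-hydroxy-4,4,7a-trimethyl-2,4,5,6,7,7a-hexahydro-1-benzofuran-2-yl]-5-[(2E)-4-hydroxy-2-methylbut-2-en-1-ylidene]furan-2(5H)-one
Conditions: AuCl3 (cat.), THF, 0 °C → rt, dark
Reagents that add atoms: none
Why: Gold-catalysed 5-endo-trig cycloisomerisation of an α-hydroxyallene: the C5 hydroxyl adds to C8 anti to gold in the plane of C1–C6–C5, so the allene axis is transferred to C8 (butenolide cis to the C4 methylene, 8R) as ring C closes.

Step 19
Reactants: 27 (5Z)-3-[(2R,6S,7aR)-6-hydroxy-4,4,7a-trimethyl-2,4,5,6,7,7a-hexahydro-1-benzofuran-2-yl]-5-[(2E)-4-hydroxy-2-methylbut-2-en-1-ylidene]furan-2(5H)-one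
Product: 28 (2E,4Z)-4-{4-[(2R,6S,7aR)-6-hydroxy-4,4,7a-trimethyl-2,4,5,6,7,7a-hexahydro-1-benzofuran-2-yl]-5-oxofuran-2(5H)-ylidene}-3-methylbut-2-enal
Conditions: MnO2, CH2Cl2, rt, dark
Reagents that add atoms: none
Why: MnO2 should oxidise only the allylic primary alcohol and leave the saturated secondary C3 hydroxyl alone (chemoselective allylic oxidation).

Step 20
Reactants: 28 (2E,4Z)-4-{4-[(2R,6S,7aR)-6-hydroxy-4,4,7a-trimethyl-2,4,5,6,7,7a-hexahydro-1-benzofuran-2-yl]-5-oxofuran-2(5H)-ylidene}-3-methylbut-2-enal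
Product: 29 (5Z)-3-[(2R,6S,7aR)-6-hydroxy-4,4,7a-trimethyl-2,4,5,6,7,7a-hexahydro-1-benzofuran-2-yl]-5-[(2E,4E)-5-iodo-2-methylpenta-2,4-dien-1-ylidene]furan-2(5H)-one
Conditions: CHI3, CrCl2, THF, 0 °C → rt, dark
Reagents that add atoms: iodoform, IC(I)I
Why: Takai iodo-olefination: the geminal dichromium reagent from CHI3 and CrCl2 should convert the aldehyde into the E-alkenyl iodide (C15=C15') and tolerate the free hydroxyl and the lactone.

Step 21
Reactants: 13 (1R)-3,5,5-trimethyl-4-[(3E,5E)-3-methyl-6-(tributylstannyl)hexa-3,5-dien-1-yn-1-yl]cyclohex-3-en-1-ol; 29 (5Z)-3-[(2R,6S,7aR)-6-hydroxy-4,4,7a-trimethyl-2,4,5,6,7,7a-hexahydro-1-benzofuran-2-yl]-5-[(2E,4E)-5-iodo-2-methylpenta-2,4-dien-1-ylidene]furan-2(5H)-one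
Product: 30 (5Z)-3-[(2R,6S,7aR)-6-hydroxy-4,4,7a-trimethyl-2,4,5,6,7,7a-hexahydro-1-benzofuran-2-yl]-5-{(2E,4E,6E,8E)-11-[(4R)-4-hydroxy-2,6,6-trimethylcyclohex-1-en-1-yl]-2,9-dimethylundeca-2,4,6,8-tetraen-10-yn-1-ylidene}furan-2(5H)-one
Conditions: Pd2(dba)3·CHCl3 (cat.), AsPh3, DMF/THF, 25 °C, degassed, dark
Reagents that add atoms: none
Why: Stille cross-coupling: zerovalent palladium inserts into the C15'–I bond of 29 with retention, the dienyl group of 13 passes from tin to palladium with retention, and reductive elimination forms the C12'–C15' single bond. The closest known reaction type is the Pd2(dba)3/AsPh3-mediated coupling of alkenyl iodides with alkenylstannanes used to assemble polyenes and carotenoid butenolides. No ring is closed and no stereocentre is created; the stereochemical demand is retention of the four E chain olefins and the Z ylidene, which the stereoretentive elementary steps secure. The selectivity needed is reaction at the C–I bond only, in the presence of the butenolide, the C7'≡C8' alkyne, the allylic C8–O ether and two free hydroxyls; neutral, base-free conditions secure this, and because both reacting carbons are unsubstituted CH termini far from the methyl branches, transmetalation should be fast at room temperature. Degassed solvent and exclusion of light should keep the polyene from isomerising.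

**Compound list**

1 | (4R,6R)-4-hydroxy-2,2,6-trimethylcyclohexan-1-one (actinol) | O=C1C(C)(C)C[C@H](O)C[C@H]1C | starting material
2 | (4R,6R)-4-(tert-butyldimethylsilyloxy)-2,2,6-trimethylcyclohexan-1-one | O=C1C(C)(C)C[C@H](O[Si](C)(C)C(C)(C)C)C[C@H]1C | intermediate
3 | lithium enolate of 2 | [Li+].CC1=C([O-])C(C)(C)C[C@H](O[Si](C)(C)C(C)(C)C)C1 | intermediate
4 | (4R)-4-(tert-butyldimethylsilyloxy)-2,6,6-trimethylcyclohex-1-en-1-yl trifluoromethanesulfonate | CC1=C(OS(=O)(=O)C(F)(F)F)C(C)(C)C[C@H](O[Si](C)(C)C(C)(C)C)C1 | intermediate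
5 | (2E)-3-methylpent-2-en-4-yn-1-ol | C#C/C(C)=C/CO | starting material
6 | (2E)-5-[(4R)-4-(tert-butyldimethylsilyloxy)-2,6,6-trimethylcyclohex-1-en-1-yl]-3-methylpent-2-en-4-yn-1-ol | CC1=C(C#C/C(C)=C/CO)C(C)(C)C[C@H](O[Si](C)(C)C(C)(C)C)C1 | intermediate
7 | (2E)-5-[(4R)-4-(tert-butyldimethylsilyloxy)-2,6,6-trimethylcyclohex-1-en-1-yl]-3-methylpent-2-en-4-ynal | CC1=C(C#C/C(C)=C/C=O)C(C)(C)C[C@H](O[Si](C)(C)C(C)(C)C)C1 | intermediate
8 | diiodomethane | ICI | starting material
9 | Bu3SnCl (tributyltin chloride) | CCCC[Sn](CCCC)(CCCC)Cl | starting material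
10 | diiodomethyllithium | [Li]C(I)I | intermediate
11 | tributyl(diiodomethyl)stannane | CCCC[Sn](CCCC)(CCCC)C(I)I | intermediate
12 | tributyl{(1E,3E)-6-[(4R)-4-(tert-butyldimethylsilyloxy)-2,6,6-trimethylcyclohex-1-en-1-yl]-4-methylhexa-1,3-dien-5-yn-1-yl}stannane | CC1=C(C#C/C(C)=C/C=C/[Sn](CCCC)(CCCC)CCCC)C(C)(C)C[C@H](O[Si](C)(C)C(C)(C)C)C1 | intermediate
13 | (1R)-3,5,5-trimethyl-4-[(3E,5E)-3-methyl-6-(tributylstannyl)hexa-3,5-dien-1-yn-1-yl]cyclohex-3-en-1-ol | CC1=C(C#C/C(C)=C/C=C/[Sn](CCCC)(CCCC)CCCC)C(C)(C)C[C@H](O)C1 | intermediate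
14 | methyl (4R)-4-(tert-butyldimethylsilyloxy)-2,6,6-trimethylcyclohex-1-ene-1-carboxylate | CC1=C(C(=O)OC)C(C)(C)C[C@H](O[Si](C)(C)C(C)(C)C)C1 | intermediate
15 | (4R)-4-(tert-butyldimethylsilyloxy)-2,6,6-trimethylcyclohex-1-ene-1-carbaldehyde | CC1=C(C=O)C(C)(C)C[C@H](O[Si](C)(C)C(C)(C)C)C1 | intermediate
16 | [(4R)-4-(tert-butyldimethylsilyloxy)-2,6,6-trimethylcyclohex-1-en-1-yl]methanol | CC1=C(CO)C(C)(C)C[C@H](O[Si](C)(C)C(C)(C)C)C1 | intermediate
17 | [(1R,4S,6R)-4-(tert-butyldimethylsilyloxy)-2,2,6-trimethyl-7-oxabicyclo[4.1.0]heptan-1-yl]methanol (oxirane anti to the silyloxy group) | OC[C@@]12O[C@]1(C)C[C@@H](O[Si](C)(C)C(C)(C)C)CC2(C)C | intermediate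
18 | (1S,4S,6R)-4-(tert-butyldimethylsilyloxy)-2,2,6-trimethyl-7-oxabicyclo[4.1.0]heptane-1-carbaldehyde | O=C[C@@]12O[C@]1(C)C[C@@H](O[Si](C)(C)C(C)(C)C)CC2(C)C | intermediate
19 | tert-butyl{[(1R,3S,6R)-6-ethynyl-1,5,5-trimethyl-7-oxabicyclo[4.1.0]heptan-3-yl]oxy}dimethylsilane | C#C[C@@]12O[C@]1(C)C[C@@H](O[Si](C)(C)C(C)(C)C)CC2(C)C | intermediate
20 | (1R,3S,6R)-6-ethynyl-1,5,5-trimethyl-7-oxabicyclo[4.1.0]heptan-3-ol | C#C[C@@]12O[C@]1(C)C[C@@H](O)CC2(C)C | intermediate
21 | propiolic acid | C#CC(=O)O | starting material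
22 | (2E)-2,3-dibromoprop-2-enoic acid | Br/C=C(/Br)C(=O)O | intermediate
23 | (2E,6E)-2-bromo-8-hydroxy-6-methylocta-2,6-dien-4-ynoic acid | OC/C=C(C)/C#C/C=C(/Br)C(=O)O | intermediate
24 | (5Z)-3-bromo-5-[(2E)-4-hydroxy-2-methylbut-2-en-1-ylidene]furan-2(5H)-one | OC/C=C(C)/C=C1/C=C(Br)C(=O)O1 | intermediate
25 | (5Z)-3-{[(1R,4S,6R)-4-hydroxy-2,2,6-trimethyl-7-oxabicyclo[4.1.0]heptan-1-yl]ethynyl}-5-[(2E)-4-hydroxy-2-methylbut-2-en-1-ylidene]furan-2(5H)-one | OC/C=C(C)/C=C1/C=C(C#C[C@@]23O[C@]2(C)C[C@@H](O)CC3(C)C)C(=O)O1 | intermediate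
26 | (5Z)-3-{2-[(2R,4S)-2,4-dihydroxy-2,6,6-trimethylcyclohexylidene]ethenyl}-5-[(2E)-4-hydroxy-2-methylbut-2-en-1-ylidene]furan-2(5H)-one, S allene axis (butenolide on the side of the tertiary hydroxyl) | OC/C=C(C)/C=C1/C=C(C=[C@]=C2C(C)(C)C[C@H](O)C[C@@]2(C)O)C(=O)O1 | intermediate
27 | (5Z)-3-[(2R,6S,7aR)-6-hydroxy-4,4,7a-trimethyl-2,4,5,6,7,7a-hexahydro-1-benzofuran-2-yl]-5-[(2E)-4-hydroxy-2-methylbut-2-en-1-ylidene]furan-2(5H)-one | OC/C=C(C)/C=C1/C=C([C@H]2C=C3C(C)(C)C[C@H](O)C[C@@]3(C)O2)C(=O)O1 | intermediate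
28 | (2E,4Z)-4-{4-[(2R,6S,7aR)-6-hydroxy-4,4,7a-trimethyl-2,4,5,6,7,7a-hexahydro-1-benzofuran-2-yl]-5-oxofuran-2(5H)-ylidene}-3-methylbut-2-enal | O=C/C=C(C)/C=C1/C=C([C@H]2C=C3C(C)(C)C[C@H](O)C[C@@]3(C)O2)C(=O)O1 | intermediate
29 | (5Z)-3-[(2R,6S,7aR)-6-hydroxy-4,4,7a-trimethyl-2,4,5,6,7,7a-hexahydro-1-benzofuran-2-yl]-5-[(2E,4E)-5-iodo-2-methylpenta-2,4-dien-1-ylidene]furan-2(5H)-one | I/C=C/C=C(C)/C=C1/C=C([C@H]2C=C3C(C)(C)C[C@H](O)C[C@@]3(C)O2)C(=O)O1 | intermediate
30 | (5Z)-3-[(2R,6S,7aR)-6-hydroxy-4,4,7a-trimethyl-2,4,5,6,7,7a-hexahydro-1-benzofuran-2-yl]-5-{(2E,4E,6E,8E)-11-[(4R)-4-hydroxy-2,6,6-trimethylcyclohex-1-en-1-yl]-2,9-dimethylundeca-2,4,6,8-tetraen-10-yn-1-ylidene}furan-2(5H)-one | CC1=C(C#C/C(C)=C/C=C/C=C/C=C(C)/C=C2/C=C([C@H]3C=C4C(C)(C)C[C@H](O)C[C@@]4(C)O3)C(=O)O2)C(C)(C)C[C@H](O)C1 | target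

**Step count and risks**

Total step count: 21. Longest linear sequence: 14 steps (1 → 2 → 4 → 14 → 16 → 17 → 18 → 19 → 20 → 25 → 26 → 27 → 28 → 29 → 30).

Steps most likely to fail:

1. Step 17. The anti-SN2' course may be lost through hydride delivery at the propargylic carbon (alkyne retained), through epimerisation of the allenylpalladium intermediate before hydride transfer, or through hydropalladation of the conjugated butenolide. The fallback sets out from 20 and comes back at 27. Hydrostannation of the terminal alkyne of 20 (Bu3SnH, PdCl2(PPh3)2, THF) should give (1R,3S,6S)-1,5,5-trimethyl-6-[(E)-2-(tributylstannyl)ethenyl]-7-oxabicyclo[4.1.0]heptan-3-ol F1. Stille coupling of F1 with bromobutenolide 24 (Pd2(dba)3·CHCl3, AsPh3, NMP) should give the 5,6-epoxy-7-ene butenolide F2. The classical acid-induced 5,6-epoxide to 5,8-furanoid rearrangement (pyridinium p-toluenesulfonate, CHCl3, 0 °C) would then give 27 together with its C8 epimer F3, to be separated by HPLC. This path also bypasses step 18, but gives up reagent-independent control at C8.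

2. Step 18. Gold or adventitious acid may ionise the doubly allylic C8–O bond and erode the configuration at C8, or the acceptor-substituted vinylallene may react sluggishly or along other gold-triggered pathways. The fallback sets out from 26 and comes back at 27. Iodocyclisation of 26 with N-iodosuccinimide (CH2Cl2, −20 °C), which adds oxygen and iodine anti across C7=C8 with the same axis-to-centre transfer, should give the 3-iodo-2,5-dihydrofuran F4. Hydrodeiodination of F4 (Pd(PPh3)4, HCO2H, Et3N, DMF) returns to 27.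

3. Step 21. Slow tin-to-palladium transmetalation may allow homocoupling, protodestannylation, or light- and oxygen-induced isomerisation and decay of the two polyene partners. The fallback sets out from 7 and comes back at 30. Takai–Utimoto borylation of 7 (Cl2CHB(pin), CrCl2, LiI, THF) should give the E-dienyl pinacol boronate F5. Desilylation (HF·pyridine, THF) gives the hydroxy boronate F6. Suzuki–Miyaura coupling of F6 with 29 (Pd(PPh3)4, TlOEt, THF/H2O, rt, dark) then forms the same C12'–C15' bond by the faster boron-to-palladium transfer.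

**Further compounds**

F1 | step 17 | (1R,3S,6S)-1,5,5-trimethyl-6-[(E)-2-(tributylstannyl)ethenyl]-7-oxabicyclo[4.1.0]heptan-3-ol | CCCC[Sn](CCCC)(CCCC)/C=C/[C@@]12O[C@]1(C)C[C@@H](O)CC2(C)C
F2 | step 17 | (5Z)-3-{(E)-2-[(1S,4S,6R)-4-hydroxy-2,2,6-trimethyl-7-oxabicyclo[4.1.0]heptan-1-yl]ethenyl}-5-[(2E)-4-hydroxy-2-methylbut-2-en-1-ylidene]furan-2(5H)-one | OC/C=C(C)/C=C1/C=C(/C=C/[C@@]23O[C@]2(C)C[C@@H](O)CC3(C)C)C(=O)O1
F3 | step 17 | (5Z)-3-[(2S,6S,7aR)-6-hydroxy-4,4,7a-trimethyl-2,4,5,6,7,7a-hexahydro-1-benzofuran-2-yl]-5-[(2E)-4-hydroxy-2-methylbut-2-en-1-ylidene]furan-2(5H)-one (C8 epimer of 27) | OC/C=C(C)/C=C1/C=C([C@@H]2C=C3C(C)(C)C[C@H](O)C[C@@]3(C)O2)C(=O)O1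
F4 | step 18 | (5Z)-3-[(2S,6S,7aR)-6-hydroxy-3-iodo-4,4,7a-trimethyl-2,4,5,6,7,7a-hexahydro-1-benzofuran-2-yl]-5-[(2E)-4-hydroxy-2-methylbut-2-en-1-ylidene]furan-2(5H)-one (same spatial arrangement at C8 as 27) | OC/C=C(C)/C=C1/C=C([C@H]2C(I)=C3C(C)(C)C[C@H](O)C[C@@]3(C)O2)C(=O)O1
F5 | step 21 | 2-{(1E,3E)-6-[(4R)-4-(tert-butyldimethylsilyloxy)-2,6,6-trimethylcyclohex-1-en-1-yl]-4-methylhexa-1,3-dien-5-yn-1-yl}-4,4,5,5-tetramethyl-1,3,2-dioxaborolane | CC1=C(C#C/C(C)=C/C=C/B2OC(C)(C)C(C)(C)O2)C(C)(C)C[C@H](O[Si](C)(C)C(C)(C)C)C1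
F6 | step 21 | (1R)-3,5,5-trimethyl-4-[(3E,5E)-3-methyl-6-(4,4,5,5-tetramethyl-1,3,2-dioxaborolan-2-yl)hexa-3,5-dien-1-yn-1-yl]cyclohex-3-en-1-ol | CC1=C(C#C/C(C)=C/C=C/B2OC(C)(C)C(C)(C)O2)C(C)(C)C[C@H](O)C1
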